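**Plan**

1. Target numbering: C1 = C(OH)(CH2OBz), C2 = CH(OBz), C3 = CH(OH), C4=C5, C6 = CHCl. The C6–Cl and C1–OH bonds are cut back to a C1–C6 vinyl epoxide (anti opening by HCl), and the epoxide to a C4=C5–C6=C1 diene epoxidised under direction of C2–OH.
2. C4=C5 is traced to loss of CO2 and H from a carboxyl group on C4. The C2–O bond is traced to the same carboxyl group attacking C2 while a C3–O–C6 ether bridge opens. The ring bonds C3–C4 and C5–C6 are cut last, by a Diels–Alder disconnection into furan-3-ylmethyl benzoate and an acrylate.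
3. Enabling feature: the cis C4=C5 alkene lies between two heteroatom-bearing sp3 carbons, C3 and C6. This is the imprint of a furan (ring carbons C6–C1–C2–C3, its oxygen bridging C3 and C6) that has added a two-carbon dienophile. The acrylate carboxyl serves as activating group, oxygen relay and leaving group (as CO2), so the acrylate acts as an acetylene equivalent.
4. Forward: the carbocycle is formed first as a 7-oxanorbornene (step 2). The oxygen bridge is exchanged for a temporary γ-lactone (step 4), the lactone is opened and CO2 expelled to give the diene (steps 6, 7), the epoxide is closed (step 8) and opened by chloride (step 10).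
5. Stereochemistry: the cycloaddition catalyst fixes C3. The endo carboxyl delivers oxygen to C2 anti to the bridge, so C2–O and C3–O are trans. C2–OH directs the epoxide syn, which sets C1. Chloride inverts C6.

Key step: step 2

Assumption: the (S)-oxazaborolidinium catalyst is taken to give the (1R,2R,4R) endo adduct 4 with this furan; if the sense of induction is the opposite, the (R)-catalyst is used and nothing else changes.

**Route**

Step 1
Reactants: 1 furan-3-ylmethanol
Product: 2 furan-3-ylmethyl benzoate
Conditions: BzCl, Et3N, DMAP (cat.), CH2Cl2, 0 °C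
Reagents that add atoms: benzoyl chloride, O=C(Cl)c1ccccc1
Why: Acylation of the primary alcohol under nucleophilic catalysis masks the hydroxyl, which would otherwise quench the Lewis-acid catalyst of step 2; no stereocentre is formed.

Step 2
Reactants: 2 furan-3-ylmethyl benzoate; 3 2,2,2-trifluoroethyl acrylate
Product: 4 2,2,2-trifluoroethyl (1R,2R,4R)-5-[(benzoyloxy)methyl]-7-oxabicyclo[2.2.1]hept-5-ene-2-carboxylate (2-endo ester)
Conditions: (S)-diphenylprolinol-derived B-(o-tolyl)oxazaborolidine·HNTf2 (20 mol %), 3 (2 equiv), CH2Cl2, −78 to −40 °C, cold Et3N quench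
Reagents that add atoms: none
Why: The furan (its C-2, C-3, C-4, C-5 become C6, C1, C2, C3 of the target) and the catalyst-bound acrylate (β- and α-carbon become C5 and C4) should combine in a concerted, asynchronous, suprafacial [4+2] cycloaddition; the closest known reaction type is the oxazaborolidinium-catalysed Diels–Alder reaction of furan with trifluoroethyl acrylate. The six-membered carbocycle C1–C6 is closed in this cycloaddition mode, through a boat-like endo transition state, as a 7-oxanorbornene. C3 and C6 are set together: their relative configuration is fixed by the oxygen bridge and their absolute configuration by the catalyst, which shields one face of the coordinated acrylate; C4 is set by the endo rule and is erased in step 7. The step needs para regioselectivity (ester-bearing carbon bonded to the unsubstituted furan C-5), endo selectivity and enantiofacial control. Para orientation is secured by the substrate: the acrylate β-carbon, which bonds first, attacks furan C-2, the terminus activated by the neighbouring CH2OBz-bearing carbon (the rule for 2-substituted dienes), and the bulkier ester-bearing carbon goes to the unhindered C-5. Low temperature should keep the kinetic endo adduct from equilibrating by cycloreversion.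

Step 3
Reactants: 4 2,2,2-trifluoroethyl (1R,2R,4R)-5-[(benzoyloxy)methyl]-7-oxabicyclo[2.2.1]hept-5-ene-2-carboxylate
Product: 5 (1R,2R,4R)-5-[(benzoyloxy)methyl]-7-oxabicyclo[2.2.1]hept-5-ene-2-carboxylic acid (2-endo acid)
Conditions: LiOH·H2O (1.1 equiv), THF/H2O, 0 °C; then 1 M HCl to pH 3
Reagents that add atoms: lithium hydroxide, [Li+].[OH-]
Why: Saponification of the activated trifluoroethyl ester should be much faster than that of the benzoate and, at 0 °C, faster than epimerisation at the ester-bearing carbon, so the endo acid needed as internal nucleophile is kept.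

Step 4
Reactants: 5 (1R,2R,4R)-5-[(benzoyloxy)methyl]-7-oxabicyclo[2.2.1]hept-5-ene-2-carboxylic acid
Product: 6 [(1R,5S,8S)-8-hydroxy-7-oxo-6-oxabicyclo[3.2.1]oct-3-en-4-yl]methyl benzoate
Conditions: [Rh(cod)Cl]2 (2.5 mol %), dppf (6 mol %), THF, 50–60 °C
Reagents that add atoms: none
Why: Proposed new method: monovalent rhodium should bind the exo face of the alkene and the bridge oxygen and insert into the allylic C6–O bond to give a π-allyl rhodium alkoxide (allyl carbons C6, C1, C2, target numbering); the endo C4 carboxyl, which can reach only C2, should then attack that terminus from the face opposite the metal (an intramolecular anti-SN2' lactonisation), so that the new C2–O bond is trans to the C3 hydroxyl released from the bridge and the alkene moves to C6=C1; the closest known reaction type is the rhodium-catalysed ring opening of oxabenzonorbornadienes and 7-oxanorbornenes by external carboxylic acids and alcohols, which gives trans-1,2 products by the same sequence, the new elements being the tethered nucleophile and the trisubstituted alkene.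

Step 5
Reactants: 6 [(1R,5S,8S)-8-hydroxy-7-oxo-6-oxabicyclo[3.2.1]oct-3-en-4-yl]methyl benzoate
Product: 7 [(1R,5S,8S)-8-[(tert-butyldimethylsilyl)oxy]-7-oxo-6-oxabicyclo[3.2.1]oct-3-en-4-yl]methyl benzoate
Conditions: TBSOTf, 2,6-lutidine, CH2Cl2, −40 to 0 °C
Reagents that add atoms: tert-butyldimethylsilyl triflate, CC(C)(C)[Si](C)(C)OS(=O)(=O)C(F)(F)F
Why: Standard silyl ether formation masks the only free hydroxyl (C3–OH), so that later only C2–OH directs the epoxidation and only the C2 and CH2 hydroxyls are benzoylated.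

Step 6
Reactants: 7 [(1R,5S,8S)-8-[(tert-butyldimethylsilyl)oxy]-7-oxo-6-oxabicyclo[3.2.1]oct-3-en-4-yl]methyl benzoate
Product: 8 cesium (1R,5S,6S)-6-[(tert-butyldimethylsilyl)oxy]-5-hydroxy-4-(hydroxymethyl)cyclohex-3-ene-1-carboxylate
Conditions: CsOH·H2O (2.2 equiv), MeOH/H2O, 0 °C to rt; evaporate, use the crude salt
Reagents that add atoms: cesium hydroxide, [Cs+].[OH-]
Why: Saponification opens the γ-lactone and cleaves the benzoate in one operation, and keeping the product as the cesium carboxylate should prevent the 1,3-cis hydroxy acid from closing back to the lactone; C2 and C3 are untouched.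

Step 7
Reactants: 8 cesium (1R,5S,6S)-6-[(tert-butyldimethylsilyl)oxy]-5-hydroxy-4-(hydroxymethyl)cyclohex-3-ene-1-carboxylate
Product: 9 (1S,6S)-6-[(tert-butyldimethylsilyl)oxy]-2-(hydroxymethyl)cyclohexa-2,4-dien-1-ol
Conditions: 9-mesityl-10-methylacridinium tetrafluoroborate (5 mol %), Co(dmgH)2(py)Cl (5 mol %), MeOH/H2O, blue LEDs, rt, argon
Reagents that add atoms: none
Why: Photocatalytic dehydrogenative decarboxylation: one-electron oxidation of the carboxylate by the excited acridinium, loss of CO2, and hydrogen-atom abstraction by the cobaloxime from the weak allylic C5–H (not the silyloxy-bearing C3–H) should give the conjugated C4=C5–C6=C1 diene with release of H2, erasing the C4 stereocentre that served as relay.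

Step 8
Reactants: 9 (1S,6S)-6-[(tert-butyldimethylsilyl)oxy]-2-(hydroxymethyl)cyclohexa-2,4-dien-1-ol
Product: 10 (1R,2R,3S,6S)-3-[(tert-butyldimethylsilyl)oxy]-1-(hydroxymethyl)-7-oxabicyclo[4.1.0]hept-4-en-2-ol
Conditions: VO(acac)2 (5 mol %), t-BuOOH (1.2 equiv), CH2Cl2, 0 °C
Reagents that add atoms: tert-butyl hydroperoxide, CC(C)(C)OO
Why: Vanadium-catalysed hydroxyl-directed epoxidation should deliver oxygen only to the C6=C1 alkene, which carries both allylic hydroxyls, and syn to the secondary C2–OH as with cyclohex-2-enols, which sets C1 and C6 (epoxide cis to C2–O, trans to C3–O); the C4=C5 alkene has no free allylic hydroxyl and should be left.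

Step 9
Reactants: 10 (1R,2R,3S,6S)-3-[(tert-butyldimethylsilyl)oxy]-1-(hydroxymethyl)-7-oxabicyclo[4.1.0]hept-4-en-2-ol
Product: 11 [(1S,2R,3S,6S)-2-(benzoyloxy)-3-[(tert-butyldimethylsilyl)oxy]-7-oxabicyclo[4.1.0]hept-4-en-1-yl]methyl benzoate
Conditions: BzCl (2.5 equiv), pyridine, DMAP (cat.), CH2Cl2, 0 °C
Reagents that add atoms: benzoyl chloride, O=C(Cl)c1ccccc1
Why: Acylation of the primary and the secondary hydroxyl installs both benzoates of the target at once, and the vinyl epoxide and silyl ether should tolerate the mildly basic conditions.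

Step 10
Reactants: 11 [(1S,2R,3S,6S)-2-(benzoyloxy)-3-[(tert-butyldimethylsilyl)oxy]-7-oxabicyclo[4.1.0]hept-4-en-1-yl]methyl benzoate
Product: 13 [(1R,2R,3S,6R)-2-(benzoyloxy)-6-chloro-1,3-dihydroxycyclohex-4-en-1-yl]methyl benzoate, via silyl-protected chlorohydrin 12 (not isolated)
Conditions: HCl (2 M in Et2O, 3 equiv), CH2Cl2, −20 to 0 °C; then THF/H2O, rt
Reagents that add atoms: hydrogen chloride, Cl
Why: Acid-promoted SN2 opening of the vinyl epoxide by chloride at the allylic carbon C6 with inversion should give the trans-chlorohydrin (Cl anti to C1–OH), the allylic carbon being favoured over the tertiary C1 flanked by two acyloxy-bearing carbons, and the same acid with water then cleaves the silyl ether, which until that point keeps C3–OH from attacking the epoxide.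

**Compound list**

1 | furan-3-ylmethanol | OCc1ccoc1 | starting material
2 | furan-3-ylmethyl benzoate | O=C(OCc1ccoc1)c1ccccc1 | intermediate
3 | 2,2,2-trifluoroethyl acrylate | C=CC(=O)OCC(F)(F)F | starting material
4 | 2,2,2-trifluoroethyl (1R,2R,4R)-5-[(benzoyloxy)methyl]-7-oxabicyclo[2.2.1]hept-5-ene-2-carboxylate (2-endo) | O=C(c1ccccc1)OCC1=C[C@H]2O[C@@H]1C[C@H]2C(=O)OCC(F)(F)F | intermediate
5 | (1R,2R,4R)-5-[(benzoyloxy)methyl]-7-oxabicyclo[2.2.1]hept-5-ene-2-carboxylic acid (2-endo) | O=C(c1ccccc1)OCC1=C[C@H]2O[C@@H]1C[C@H]2C(=O)O | intermediate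
6 | [(1R,5S,8S)-8-hydroxy-7-oxo-6-oxabicyclo[3.2.1]oct-3-en-4-yl]methyl benzoate | O=C(c1ccccc1)OCC1=CC[C@H]2C(=O)O[C@@H]1[C@H]2O | intermediate
7 | [(1R,5S,8S)-8-[(tert-butyldimethylsilyl)oxy]-7-oxo-6-oxabicyclo[3.2.1]oct-3-en-4-yl]methyl benzoate | O=C(c1ccccc1)OCC1=CC[C@H]2C(=O)O[C@@H]1[C@H]2O[Si](C)(C)C(C)(C)C | intermediate
8 | cesium (1R,5S,6S)-6-[(tert-butyldimethylsilyl)oxy]-5-hydroxy-4-(hydroxymethyl)cyclohex-3-ene-1-carboxylate | OCC1=CC[C@@H](C(=O)[O-])[C@H](O[Si](C)(C)C(C)(C)C)[C@H]1O.[Cs+] | intermediate
9 | (1S,6S)-6-[(tert-butyldimethylsilyl)oxy]-2-(hydroxymethyl)cyclohexa-2,4-dien-1-ol | OCC1=CC=C[C@H](O[Si](C)(C)C(C)(C)C)[C@H]1O | intermediate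
10 | (1R,2R,3S,6S)-3-[(tert-butyldimethylsilyl)oxy]-1-(hydroxymethyl)-7-oxabicyclo[4.1.0]hept-4-en-2-ol | OC[C@]12O[C@H]1C=C[C@H](O[Si](C)(C)C(C)(C)C)[C@H]2O | intermediate
11 | [(1S,2R,3S,6S)-2-(benzoyloxy)-3-[(tert-butyldimethylsilyl)oxy]-7-oxabicyclo[4.1.0]hept-4-en-1-yl]methyl benzoate | O=C(c1ccccc1)OC[C@]12O[C@H]1C=C[C@H](O[Si](C)(C)C(C)(C)C)[C@H]2OC(=O)c1ccccc1 | intermediate
12 | [(1R,2R,3S,6R)-2-(benzoyloxy)-3-[(tert-butyldimethylsilyl)oxy]-6-chloro-1-hydroxycyclohex-4-en-1-yl]methyl benzoate | O=C(OC[C@]1(O)[C@H](Cl)C=C[C@H](O[Si](C)(C)C(C)(C)C)[C@H]1OC(=O)c1ccccc1)c1ccccc1 | intermediate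
13 | [(1R,2R,3S,6R)-2-(benzoyloxy)-6-chloro-1,3-dihydroxycyclohex-4-en-1-yl]methyl benzoate (CNP0326102.1) | O=C(OC[C@]1(O)[C@H](Cl)C=C[C@H](O)[C@H]1OC(=O)c1ccccc1)c1ccccc1 | target

**Totals and risks**

Total steps: 10. Longest linear sequence: 10 steps, from 1.

Steps most likely to fail:

Step 4. The rhodium may fail to ionise the bridgehead C–O bond next to a trisubstituted alkene, or the allyl intermediate may lose a proton and drift toward aromatisation before the carboxylate captures it. The fallback sets out from 5, comes back at 6, and uses only known reaction types. The acid 5 is esterified with TMSCHN2 to methyl (1R,2R,4R)-5-[(benzoyloxy)methyl]-7-oxabicyclo[2.2.1]hept-5-ene-2-carboxylate F1. Hydroboration with 9-BBN from the exo face, then oxidation with NaBO3·4H2O, gives methyl 5-endo-[(benzoyloxy)methyl]-6-exo-hydroxy-7-oxabicyclo[2.2.1]heptane-2-endo-carboxylate F2. Dess–Martin periodinane gives the corresponding 6-oxo ester F3. DBU at 0 °C opens the oxygen bridge by E1cB elimination (the proton α to the ketone, the bridge oxygen β) to methyl (1R,6S)-4-[(benzoyloxy)methyl]-6-hydroxy-5-oxocyclohex-3-ene-1-carboxylate F4. Hydroxyl-directed 1,2-reduction with Me4NBH(OAc)3 gives the trans-diol methyl (1R,5S,6S)-4-[(benzoyloxy)methyl]-5,6-dihydroxycyclohex-3-ene-1-carboxylate F5, which lactonises with catalytic camphorsulfonic acid to 6.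

Step 7. Hydrogen abstraction may occur toward the silyloxy-bearing carbon, cobalt hydride may re-add to the dienol and lead to aromatisation, or the hydroxy acid may relactonise. The fallback sets out from 7, comes back at 11, and removes the carboxyl only after every hydroxyl is masked. Allyl alcohol with K2CO3 opens the lactone (and exchanges the benzoate) to allyl (1R,5S,6S)-6-[(tert-butyldimethylsilyl)oxy]-5-hydroxy-4-(hydroxymethyl)cyclohex-3-ene-1-carboxylate F6. VO(acac)2 and t-BuOOH give the epoxy diol allyl 3-[(tert-butyldimethylsilyl)oxy]-2-hydroxy-1-(hydroxymethyl)-7-oxabicyclo[4.1.0]heptane-4-carboxylate F7, with the epoxide cis to C2–OH. BzCl in pyridine gives its dibenzoate F8. Pd(PPh3)4 with morpholine frees the carboxylic acid F9. A Kochi oxidative decarboxylation (Pb(OAc)4, Cu(OAc)2, pyridine, benzene, 80 °C) then introduces the C4=C5 alkene and gives 11.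

Step 2. The benzoate may sequester the catalyst, or regio- and enantiofacial control may be poor with the substituted furan. The fallback sets out from 2, comes back at 5, and replaces asymmetric catalysis by a classical resolution. Furan 2 and acrylic acid are combined without catalyst (neat, hydroquinone, room temperature for a long time or about 1 GPa). The endo para acid is crystallised away from exo and regioisomeric acids as the racemate, that is 5 together with its enantiomer (1S,2S,4S)-5-[(benzoyloxy)methyl]-7-oxabicyclo[2.2.1]hept-5-ene-2-carboxylic acid F10. The 1-phenylethylammonium salt of 5 F11 (amine enantiomer chosen to make this diastereomeric salt the less soluble one) is recrystallised to constant rotation and acidified, which returns 5.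

Further compounds
F1 | step 4 | methyl (1R,2R,4R)-5-[(benzoyloxy)methyl]-7-oxabicyclo[2.2.1]hept-5-ene-2-carboxylate | O=C(c1ccccc1)OCC1=C[C@H]2O[C@@H]1C[C@H]2C(=O)OC
F2 | step 4 | methyl 5-endo-[(benzoyloxy)methyl]-6-exo-hydroxy-7-oxabicyclo[2.2.1]heptane-2-endo-carboxylate | O=C(c1ccccc1)OC[C@@H]1[C@@H](O)[C@H]2O[C@@H]1C[C@H]2C(=O)OC
F3 | step 4 | methyl 5-endo-[(benzoyloxy)methyl]-6-oxo-7-oxabicyclo[2.2.1]heptane-2-endo-carboxylate | O=C(c1ccccc1)OC[C@@H]1C(=O)[C@H]2O[C@@H]1C[C@H]2C(=O)OC
F4 | step 4 | methyl (1R,6S)-4-[(benzoyloxy)methyl]-6-hydroxy-5-oxocyclohex-3-ene-1-carboxylate | O=C(c1ccccc1)OCC1=CC[C@@H](C(=O)OC)[C@H](O)C1=O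
F5 | step 4 | methyl (1R,5S,6S)-4-[(benzoyloxy)methyl]-5,6-dihydroxycyclohex-3-ene-1-carboxylate | O=C(c1ccccc1)OCC1=CC[C@@H](C(=O)OC)[C@H](O)[C@H]1O
F6 | step 7 | allyl (1R,5S,6S)-6-[(tert-butyldimethylsilyl)oxy]-5-hydroxy-4-(hydroxymethyl)cyclohex-3-ene-1-carboxylate | OCC1=CC[C@@H](C(=O)OCC=C)[C@H](O[Si](C)(C)C(C)(C)C)[C@H]1O
F7 | step 7 | allyl 3-[(tert-butyldimethylsilyl)oxy]-2-hydroxy-1-(hydroxymethyl)-7-oxabicyclo[4.1.0]heptane-4-carboxylate (epoxide cis to C2–OH) | OC[C@]12O[C@H]1C[C@@H](C(=O)OCC=C)[C@H](O[Si](C)(C)C(C)(C)C)[C@H]2O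
F8 | step 7 | allyl 2-(benzoyloxy)-1-[(benzoyloxy)methyl]-3-[(tert-butyldimethylsilyl)oxy]-7-oxabicyclo[4.1.0]heptane-4-carboxylate | O=C(c1ccccc1)OC[C@]12O[C@H]1C[C@@H](C(=O)OCC=C)[C@H](O[Si](C)(C)C(C)(C)C)[C@H]2OC(=O)c1ccccc1
F9 | step 7 | 2-(benzoyloxy)-1-[(benzoyloxy)methyl]-3-[(tert-butyldimethylsilyl)oxy]-7-oxabicyclo[4.1.0]heptane-4-carboxylic acid | O=C(c1ccccc1)OC[C@]12O[C@H]1C[C@@H](C(=O)O)[C@H](O[Si](C)(C)C(C)(C)C)[C@H]2OC(=O)c1ccccc1
F10 | step 2 | (1S,2S,4S)-5-[(benzoyloxy)methyl]-7-oxabicyclo[2.2.1]hept-5-ene-2-carboxylic acid (enantiomer of 5) | O=C(c1ccccc1)OCC1=C[C@@H]2O[C@H]1C[C@@H]2C(=O)O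
F11 | step 2 | 1-phenylethylammonium (1R,2R,4R)-5-[(benzoyloxy)methyl]-7-oxabicyclo[2.2.1]hept-5-ene-2-carboxylate (amine drawn without its configuration) | O=C(c1ccccc1)OCC1=C[C@H]2O[C@@H]1C[C@H]2C(=O)[O-].CC([NH3+])c1ccccc1
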